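## Structural features

Agastinol is a 7,9'-epoxylignan. One oxolane (ring A: O1, C2, C3, C4, C5) carries a guaiacyl group (ring B) directly on C2, an acyloxymethyl arm (C6) on C3 and a guaiacylmethyl arm (C7 with ring C) on C4, and the C6 oxygen is esterified by 4-hydroxybenzoic acid (ring D). C2, C3 and C4 are contiguous stereocentres, (2R,3S,4S): aryl and C6 are trans, C6 and the benzyl arm are cis, so aryl and benzyl are trans; C5 is an unsubstituted CH2. Because of the 3,4-cis relationship the target is not the all-trans, lowest-energy arrangement, so equilibrating every centre cannot deliver it. The fragile groups are the benzylic ether C2–O1 (acid ionisation, hydrogenolysis, quinone-methide formation once the para phenol is free), three oxidisable phenols and the alkyl aryl-ester. The real difficulty is to set three adjacent ring stereocentres from acyclic material, keep C2 intact, and finish with an unmasking that is neither reductive nor strongly basic. The key step reads O1–C2(aryl)–C3(C6)–C4(C7)–C5H2 as a 3-formyloxolane: C5 is a formaldehyde carbon, C4–C5 is the bond of a 2-oxonia-Cope shift, and C2–C3 is an aldol bond between a C3=C6 enol and an aryl-stabilised oxocarbenium ion O1=C2.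

## Logic of the disconnections

17 ⇒ 16. The three phenolic O–acetyl bonds are cut. Free phenols would compete in the esterification, and a free phenol para to C2 makes the benzylic ether labile. The gain is a single mild final operation. The forward step must cleave aryl acetates without touching the alkyl benzoate or C2–O1.

16 ⇒ 14 + 15. The acyl–O bond at C6 is cut, which removes ring D and leaves a primary alcohol. The demand is a neutral esterification that tolerates two aryl acetates.

14 ⇒ 13. C6 is raised to the aldehyde level, which exposes the 3-formyloxolane retron and makes C3 enolisable. That lability is used deliberately to correct C3. The reduction must spare aryl acetates.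

13 ⇒ 9 (through 12, 11 and 10). C2–C3 (aldol) and C4–C5 (oxonia-Cope) are cut and O1 is rejoined to C5 as a methylene acetal. 13 and 9 are isomers, so the ring and all three stereocentres are traced to an erythro diol, an E alkene and a formaldehyde carbon. The forward step needs ionisation at the acetal carbon, chirality transfer through one chair, retention of the C2/C4 relationship during closure, and a favourable C3 equilibrium. A descriptor check shows no structure needs correcting: 9 is the cis-(4S,5R) acetal of the erythro diol, the benzylic S centre becomes C2 (R) without inversion, and C3 is R in 13 but S in 14, 16 and 17 for the same geometry, only because CIP ranks change. What does need correcting is the expectation at C3: the cascade should give 12 first, so the equilibration to 13 is a planned operation, not an optional one.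

9 ⇒ 7 + 8. The C3=C4 alkene is cut by cross-metathesis, splitting the skeleton into two vanilloid halves. The second aryl acetate arrives with 8 only after the last basic operation. The step must give the E isomer, because the geometry becomes the C4 configuration.

7 ⇒ 5 + 6. The two acetal C–O bonds are cut and C5 becomes a formaldehyde equivalent. The acid used must not ionise the benzylic or allylic carbinol, which is why the aryl group is already acetylated.

5 ⇒ 4. The phenolic O–acetyl bond is cut. This corrects a weak point: any ester cleavage that frees the diol also strips an aryl acetate, so the acetate is treated as sacrificial up to 4 and is put back chemoselectively (phenoxide against neutral alcohols) before acid is used.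

4 ⇒ 1 + 2 (through 3). The C–C bond between the two carbinol carbons is cut by an enantioselective anti-(acyloxy)allylation. Both diol stereocentres come from one catalytic step on two purchasable pieces. The demand is anti selectivity, high ee, and survival of the phenolic acetate until the C–C bond has formed.

## Other disconnections considered

Alternative 1: Cut O1–C2, C2–C3 and C4–C5 together. Aldehyde A1 and silyl alcohol A2 are joined with Me3SiCl to an α-chloro silylmethyl ether, CsF releases the carbonyl ylide, and this adds across the alkene of butenolide A3 anti to its aryl group to give bicyclic lactone A4.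
- In favour: three ring bonds and three stereocentres arise in one convergent operation. The cis ring fusion enforces the C3/C4 cis relationship, which is better than the chosen plan, where C3 rests on an equilibrium.
- Against: the regiochemistry and exo selectivity of an unsymmetrical, non-stabilised ylide are uncertain. Fluoride is basic enough to enolise A3 at its only stereocentre. Later the benzylic lactone C–O bond must be hydrogenolysed beside the equally benzylic C2–O1 bond, and C6 must be acylated beside free phenols.
- Comparison: both plans relay one resident element of chirality; a concerted cycloaddition replaces a cationic cascade; step economy is about equal once A3 is made.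

Alternative 2: Cut C3–C4 and the C7–aryl bond. With NiBr2(dme), 4,4'-di-tert-butyl-2,2'-bipyridine and Zn, secondary iodide A5 gives the C3 radical, which closes 5-exo onto the allyl ether; the C7 radical is then arylated with A6 to give A7.
- In favour: the ester is already in place and only debenzylation remains, so the end game is shorter (better). The chair-like 5-exo transition state should give C2/C3 trans and C3/C4 cis kinetically, which is better than relying on an equilibrium at C3.
- Against: the radical precursor is β to two oxygen leaving groups, so reduction to an organometal invites β-elimination. Uncyclised arylation can compete. Three benzyl ethers must be hydrogenolysed in the presence of C2–O1. A5 needs regiocontrolled functionalisation of an arylglycerol.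
- Comparison: overall length is equal or slightly shorter, and the chosen acetates avoid the hydrogenolysis.

Alternative 3: Cut C3–C4 by ring contraction. Irradiation of diazo ketone A8 in methanol gives the carbene; the benzyl-bearing carbon migrates with retention and the ketene is trapped as ester A9.
- In favour: C2 comes from a catalytic asymmetric hetero-Diels–Alder reaction, and the benzyl group sits equatorial, trans to aryl, before migration, so the C2/C4 relationship is more secure than in the chosen plan (better). An ester is less prone than an aldehyde to ring-opening β-elimination (equal or better).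
- Against: C3 again depends on ketene protonation or later epimerisation (an equal weakness). The benzylic, oxygen-bearing C–H next to the carbene invites a 1,2-hydride shift to the enone. The basic diazo transfer can open the β-alkoxy ketone.
- Comparison: the sequence is about one step longer than the chosen plan.

Key step: step 5

Assumption: the (R) antipode of SEGPHOS is taken to give the (1S,2R) diol by analogy with related carbonyl allylations; if the sense is opposite, the (S) ligand is used and nothing else changes.

## Route

Step 1
Reactants: 1 4-formyl-2-methoxyphenyl acetate (vanillin acetate); 2 prop-2-ene-1,1-diyl diacetate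
Product: 4 4-[(1S,2R)-1,2-dihydroxybut-3-en-1-yl]-2-methoxyphenol, via anti hydroxy acetate 3 (not isolated)
Conditions: [Ir(cod)Cl]2 (2.5 mol%), (R)-SEGPHOS (5 mol%), 4-cyano-3-nitrobenzoic acid (10 mol%), Cs2CO3 (20 mol%), i-PrOH (2 equiv), THF, 90 °C; then K2CO3, MeOH, rt
Reagents that add atoms: none
Why: Iridium-catalysed transfer-hydrogenative anti-(α-acyloxy)allylation of an aryl aldehyde: the [Ir(cod)Cl]2/SEGPHOS/nitrobenzoate catalyst ionises 2 to an (E)-γ-acetoxy-σ-allyliridium species that adds through a closed chair, which sets the anti (erythro) pair, while the bisphosphine selects the aldehyde face and hence the (1S,2R) series; methanolysis then removes the secondary acetate (and any migrated isomer) together with the phenolic acetate, so loss of the latter after C–C bond formation does no harm.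

Step 2
Reactants: 4 4-[(1S,2R)-1,2-dihydroxybut-3-en-1-yl]-2-methoxyphenol
Product: 5 4-[(1S,2R)-1,2-dihydroxybut-3-en-1-yl]-2-methoxyphenyl acetate
Conditions: Ac2O (1.1 equiv), NaOH (1.1 equiv), H2O/THF, 0 °C
Reagents that add atoms: acetic anhydride, CC(=O)OC(C)=O
Why: Schotten–Baumann acetylation: in cold aqueous base only the phenol is ionised and the phenoxide is acylated far faster than the neutral secondary alcohols; the acetoxyaryl group so formed also tempers the benzylic carbinol against acid in the following steps.

Step 3
Reactants: 5 4-[(1S,2R)-1,2-dihydroxybut-3-en-1-yl]-2-methoxyphenyl acetate; 6 dimethoxymethane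
Product: 7 4-[(4S,5R)-5-ethenyl-1,3-dioxolan-4-yl]-2-methoxyphenyl acetate
Conditions: CH2(OMe)2 (excess), LiBr, TsOH·H2O (10 mol%), CH2Cl2, rt
Reagents that add atoms: none
Why: Acid-catalysed transacetalisation (methylene acetal formation of a 1,2-diol); the erythro diol closes to the cis-4,5-disubstituted dioxolane and both carbinol centres are untouched because no C–O bond at a stereocentre is broken.

Step 4
Reactants: 7 4-[(4S,5R)-5-ethenyl-1,3-dioxolan-4-yl]-2-methoxyphenyl acetate; 8 2-methoxy-4-(prop-2-en-1-yl)phenyl acetate (eugenol acetate)
Product: 9 (4S,5R)-4-(4-acetoxy-3-methoxyphenyl)-5-[(E)-3-(4-acetoxy-3-methoxyphenyl)prop-1-enyl]-1,3-dioxolane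
Conditions: second-generation Grubbs catalyst (H2IMes)(PCy3)Cl2Ru=CHPh (5 mol%), 8 (3 equiv), 1,4-benzoquinone (10 mol%), CH2Cl2, 40 °C
Reagents that add atoms: none
Why: Olefin cross-metathesis of a slowly dimerising, allylically branched alkene with an excess of a readily dimerising allylarene; secondary metathesis should bring the product to the E isomer, which is needed because the alkene geometry becomes the C4 configuration in step 5, and benzoquinone suppresses Ru–H migration of the allylarene double bond.

Step 5
Reactants: 9 (4S,5R)-4-(4-acetoxy-3-methoxyphenyl)-5-[(E)-3-(4-acetoxy-3-methoxyphenyl)prop-1-enyl]-1,3-dioxolane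
Product: 13 (2R,3R,4S)-2-(4-acetoxy-3-methoxyphenyl)-4-[(4-acetoxy-3-methoxyphenyl)methyl]oxolane-3-carbaldehyde, via methylene oxocarbenium stannate 10 (not isolated), via benzylidene oxocarbenium tin enolate 11 (not isolated), via C3-epimeric aldehyde 12 (not isolated)
Conditions: SnCl4 (3 equiv), CH2Cl2, −78 → −20 °C; aq. NaHCO3; then DBU (0.1 equiv), CH2Cl2, 0 °C
Reagents that add atoms: none
Why: SnCl4 opens the methylene acetal reversibly, and because only the ion with the oxocarbenium on the benzylic oxygen (10) is a 2-oxonia-1,5-diene, both ring-opening modes funnel into it. A 2-oxonia-Cope shift through a chair in which the aryl group, the stannyloxy group and the C7 arm of the E alkene are all equatorial forms C4–C5 and converts the formaldehyde-type cation into the aryl-conjugated (E)-oxocarbenium ion with an (E)-tin enolate (11), which is the driving force. The enolate carbon then adds to the oxocarbenium carbon in a 5-(enolexo)-endo-trig aldol closure, permissible for a cationic acceptor, forming C2–C3 and the oxolane; the closest known reaction type is the Lewis-acid Prins–pinacol (oxonia-Cope/aldol) conversion of 4-alkenyl-1,3-dioxolanes into 3-acyloxolanes. C4 (S) is substrate-controlled: the (4S,5R) acetal with an E alkene has only one all-equatorial chair, so the diol chirality is transferred to C4. C2 (R) should result from collapse of 11 on the face from which C6 departed (least motion, stereochemically the same as a pinacol shift with retention), which puts aryl trans to the benzyl arm. C3 is expected to emerge with formyl cis to aryl (12) for the same topological reason, and catalytic DBU in an aprotic solvent then equilibrates this one enolisable centre to 13, where formyl is trans to the directly attached aryl group and cis only to the slimmer CH2Ar arm. The step needs ionisation at the acetal carbon in preference to the benzylic and allylic C–O bonds and a closure faster than rotation or hydrolysis of 11; the para-acetoxy groups secure the first by damping both arenes while still leaving the C2 cation aryl-stabilised.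

Step 6
Reactants: 13 (2R,3R,4S)-2-(4-acetoxy-3-methoxyphenyl)-4-[(4-acetoxy-3-methoxyphenyl)methyl]oxolane-3-carbaldehyde
Product: 14 [(2R,3S,4S)-2-(4-acetoxy-3-methoxyphenyl)-4-[(4-acetoxy-3-methoxyphenyl)methyl]oxolan-3-yl]methanol
Conditions: NaBH4, THF/EtOH, −20 °C
Reagents that add atoms: none
Why: Borohydride reduction of an aldehyde is much faster than attack on aryl acetates at low temperature; it freezes the C3 configuration, and any C3-epimeric alcohol should be separable by chromatography at this stage.

Step 7
Reactants: 14 [(2R,3S,4S)-2-(4-acetoxy-3-methoxyphenyl)-4-[(4-acetoxy-3-methoxyphenyl)methyl]oxolan-3-yl]methanol; 15 4-acetoxybenzoic acid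
Product: 16 [(2R,3S,4S)-2-(4-acetoxy-3-methoxyphenyl)-4-[(4-acetoxy-3-methoxyphenyl)methyl]oxolan-3-yl]methyl 4-acetoxybenzoate
Conditions: PPh3, DIAD, THF, 0 °C → rt
Reagents that add atoms: none
Why: Mitsunobu esterification of a primary alcohol with a carboxylic acid; the neutral conditions leave the aryl acetates and the benzylic ether alone and no stereocentre is involved.

Step 8
Reactants: 16 [(2R,3S,4S)-2-(4-acetoxy-3-methoxyphenyl)-4-[(4-acetoxy-3-methoxyphenyl)methyl]oxolan-3-yl]methyl 4-acetoxybenzoate
Product: 17 agastinol, [(2R,3S,4S)-2-(4-hydroxy-3-methoxyphenyl)-4-[(4-hydroxy-3-methoxyphenyl)methyl]oxolan-3-yl]methyl 4-hydroxybenzoate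
Conditions: NH4OAc, MeOH/H2O (4:1), rt
Reagents that add atoms: none
Why: Ammonium acetate-mediated methanolysis is selective for aryl acetates: the three phenolic acetates are cleaved while the alkyl benzoate, still less electrophilic once its para phenol is free, and the acid- and hydrogenolysis-sensitive benzylic ether are left intact.

## Compound list

1 | 4-formyl-2-methoxyphenyl acetate (vanillin acetate) | COc1cc(C=O)ccc1OC(C)=O | starting material
2 | prop-2-ene-1,1-diyl diacetate | C=CC(OC(C)=O)OC(C)=O | starting material
3 | (1S,2R)-1-(4-acetoxy-3-methoxyphenyl)-1-hydroxybut-3-en-2-yl acetate | CC(=O)Oc1ccc([C@H](O)[C@H](OC(C)=O)C=C)cc1OC | intermediate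
4 | 4-[(1S,2R)-1,2-dihydroxybut-3-en-1-yl]-2-methoxyphenol | COc1cc([C@H](O)[C@H](O)C=C)ccc1O | intermediate
5 | 4-[(1S,2R)-1,2-dihydroxybut-3-en-1-yl]-2-methoxyphenyl acetate | CC(=O)Oc1ccc([C@H](O)[C@H](O)C=C)cc1OC | intermediate
6 | dimethoxymethane | COCOC | starting material
7 | 4-[(4S,5R)-5-ethenyl-1,3-dioxolan-4-yl]-2-methoxyphenyl acetate | CC(=O)Oc1ccc([C@@H]2OCO[C@@H]2C=C)cc1OC | intermediate
8 | 2-methoxy-4-(prop-2-en-1-yl)phenyl acetate (eugenol acetate) | COc1cc(CC=C)ccc1OC(C)=O | starting material
9 | (4S,5R)-4-(4-acetoxy-3-methoxyphenyl)-5-[(E)-3-(4-acetoxy-3-methoxyphenyl)prop-1-enyl]-1,3-dioxolane | CC(=O)Oc1ccc([C@@H]2OCO[C@@H]2/C=C/Cc2ccc(OC(C)=O)c(OC)c2)cc1OC | intermediate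
10 | ring-opened O-methylene oxocarbenium ion of 9, allylic oxygen bound to SnCl4 | C=[O+][C@@H](c1ccc(OC(C)=O)c(OC)c1)[C@H](O[Sn-](Cl)(Cl)(Cl)Cl)/C=C/Cc1ccc(OC(C)=O)c(OC)c1 | intermediate
11 | (E)-O-alkyl benzylidene oxocarbenium ion carrying the (E)-tin enolate, (S) at the benzyl-bearing carbon | CC(=O)Oc1ccc(/C=[O+]/C[C@@H](Cc2ccc(OC(C)=O)c(OC)c2)/C=C/O[Sn-](Cl)(Cl)(Cl)Cl)cc1OC | intermediate
12 | (2R,3S,4S)-2-(4-acetoxy-3-methoxyphenyl)-4-[(4-acetoxy-3-methoxyphenyl)methyl]oxolane-3-carbaldehyde (formyl cis to aryl) | COc1cc(C[C@@H]2CO[C@@H](c3ccc(OC(C)=O)c(OC)c3)[C@H]2C=O)ccc1OC(C)=O | intermediate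
13 | (2R,3R,4S)-2-(4-acetoxy-3-methoxyphenyl)-4-[(4-acetoxy-3-methoxyphenyl)methyl]oxolane-3-carbaldehyde (formyl trans to aryl) | COc1cc(C[C@@H]2CO[C@@H](c3ccc(OC(C)=O)c(OC)c3)[C@@H]2C=O)ccc1OC(C)=O | intermediate
14 | [(2R,3S,4S)-2-(4-acetoxy-3-methoxyphenyl)-4-[(4-acetoxy-3-methoxyphenyl)methyl]oxolan-3-yl]methanol | COc1cc(C[C@@H]2CO[C@@H](c3ccc(OC(C)=O)c(OC)c3)[C@@H]2CO)ccc1OC(C)=O | intermediate
15 | 4-acetoxybenzoic acid | CC(=O)Oc1ccc(C(=O)O)cc1 | starting material
16 | [(2R,3S,4S)-2-(4-acetoxy-3-methoxyphenyl)-4-[(4-acetoxy-3-methoxyphenyl)methyl]oxolan-3-yl]methyl 4-acetoxybenzoate | COc1cc(C[C@@H]2CO[C@@H](c3ccc(OC(C)=O)c(OC)c3)[C@@H]2COC(=O)c2ccc(OC(C)=O)cc2)ccc1OC(C)=O | intermediate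
17 | agastinol | COc1cc(C[C@@H]2CO[C@@H](c3ccc(O)c(OC)c3)[C@@H]2COC(=O)c2ccc(O)cc2)ccc1O | target

## Step count and least certain steps

Total step count: 8. Longest linear sequence: 8 steps (1 → 4 → 5 → 7 → 9 → 13 → 14 → 16 → 17); 2, 6, 8 and 15 enter as purchased pieces.

**Step 5 (key step).** The most likely failure is loss of stereochemical memory or fragmentation at the stage of the open ion pair 11. The 5-endo aldol closure is slow, so bond rotation can erode the C2/C4 trans relationship and hydrolysis can expel 1. The C3 equilibrium may also favour 13 only modestly, since both epimers have one cis contact, and prolonged base could scramble C2 by reversible β-elimination of the ring oxygen.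

Fallback, setting out from 1 and returning at 14 (the ring is closed by a radical instead of a cation):
- Wittig homologation of 1 with (triphenylphosphoranylidene)acetaldehyde gives (E)-3-(4-acetoxy-3-methoxyphenyl)prop-2-enal F1.
- Luche reduction (NaBH4, CeCl3) gives (E)-3-(4-acetoxy-3-methoxyphenyl)prop-2-en-1-ol F2.
- Sharpless asymmetric epoxidation (Ti(O-i-Pr)4, D-(−)-diethyl tartrate, t-BuOOH) gives [(2R,3R)-3-(4-acetoxy-3-methoxyphenyl)oxiran-2-yl]methanol F3.
- BF3·OEt2-catalysed opening of F3 at the benzylic carbon by a second portion of F2, with inversion, gives (2R,3S)-3-(4-acetoxy-3-methoxyphenyl)-3-{[(2E)-3-(4-acetoxy-3-methoxyphenyl)prop-2-en-1-yl]oxy}propane-1,2-diol F4.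
- Mitsunobu cyclodehydration (PPh3, DIAD) gives the terminal epoxide 4-[(S)-{[(2E)-3-(4-acetoxy-3-methoxyphenyl)prop-2-en-1-yl]oxy}[(2R)-oxiran-2-yl]methyl]-2-methoxyphenyl acetate F5.
- Cp2TiCl (trivalent titanium, from Cp2TiCl2 and Zn) opens the epoxide to the C3 radical, which closes 5-exo onto the cinnamyl ether through a chair-like transition state with the aryl group pseudo-equatorial. This should set C2/C3 trans and C3/C4 cis kinetically; reduction and protonation of the benzylic radical give 14.

**Step 1.** The most likely failure is premature transesterification of the phenolic acetate of 1 in the basic alcoholic medium at 90 °C. The resulting phenoxide aldehyde is a poor electrophile, and an electron-rich aldehyde may also erode anti selectivity or ee.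

Fallback, setting out from 1 and returning at 4 (a stoichiometric chiral borane replaces the catalyst): (+)-diisopinocampheylborane, from (−)-α-pinene, hydroborates allenylboronic acid pinacol ester to the (E)-γ-borylallylborane. This adds to 1 at −78 °C under neutral conditions through a chair to give the anti adduct (1R,2R)-1-(4-acetoxy-3-methoxyphenyl)-1-[bis(isopinocampheyl)boryloxy]-2-(4,4,5,5-tetramethyl-1,3,2-dioxaborolan-2-yl)but-3-ene F6. NaOH/H2O2 then replaces boron by hydroxyl with retention and cleaves the aryl acetate, giving 4.

**Step 4.** The most likely failure is incomplete E selectivity together with double-bond migration. The cis aryl group next to the vinyl group makes 7 a sluggish partner, so self-metathesis of 8 and Ru–H isomerisation of the allylarene can outrun the cross reaction, and any Z isomer would be carried into the wrong C4 configuration.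

Fallback, setting out from 7 and returning at 9 (the C7–aryl bond is made instead of the alkene): cross-metathesis of 7 with (Z)-but-2-ene-1,4-diyl diacetate gives (2E)-3-[(4R,5S)-5-(4-acetoxy-3-methoxyphenyl)-1,3-dioxolan-4-yl]prop-2-en-1-yl acetate F7. Pd(PPh3)4-catalysed allyl–aryl coupling with 2-(4-acetoxy-3-methoxyphenyl)-4,4,5,5-tetramethyl-1,3,2-dioxaborolane (KF, THF/H2O) follows. The π-allylpalladium intermediate equilibrates to its syn form and should deliver the linear E product whatever the geometry of F7. Any phenolic acetate lost to the base is restored with Ac2O/pyridine, which is safe because 9 has no other hydroxyl group.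

## Further compounds

F1 | step 5 | (E)-3-(4-acetoxy-3-methoxyphenyl)prop-2-enal | COc1cc(/C=C/C=O)ccc1OC(C)=O
F2 | step 5 | (E)-3-(4-acetoxy-3-methoxyphenyl)prop-2-en-1-ol | COc1cc(/C=C/CO)ccc1OC(C)=O
F3 | step 5 | [(2R,3R)-3-(4-acetoxy-3-methoxyphenyl)oxiran-2-yl]methanol | COc1cc([C@H]2O[C@@H]2CO)ccc1OC(C)=O
F4 | step 5 | (2R,3S)-3-(4-acetoxy-3-methoxyphenyl)-3-{[(2E)-3-(4-acetoxy-3-methoxyphenyl)prop-2-en-1-yl]oxy}propane-1,2-diol | COc1cc([C@H](OC/C=C/c2ccc(OC(C)=O)c(OC)c2)[C@H](O)CO)ccc1OC(C)=O
F5 | step 5 | 4-[(S)-{[(2E)-3-(4-acetoxy-3-methoxyphenyl)prop-2-en-1-yl]oxy}[(2R)-oxiran-2-yl]methyl]-2-methoxyphenyl acetate | COc1cc([C@H](OC/C=C/c2ccc(OC(C)=O)c(OC)c2)[C@H]2CO2)ccc1OC(C)=O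
F6 | step 1 | (1R,2R)-1-(4-acetoxy-3-methoxyphenyl)-1-[bis(isopinocampheyl)boryloxy]-2-(4,4,5,5-tetramethyl-1,3,2-dioxaborolan-2-yl)but-3-ene | CC(=O)Oc1ccc([C@H](OB([C@H]2C[C@H]3C[C@@H]([C@@H]2C)C3(C)C)[C@H]2C[C@H]3C[C@@H]([C@@H]2C)C3(C)C)[C@H](B2OC(C)(C)C(C)(C)O2)C=C)cc1OC
F7 | step 4 | (2E)-3-[(4R,5S)-5-(4-acetoxy-3-methoxyphenyl)-1,3-dioxolan-4-yl]prop-2-en-1-yl acetate | CC(=O)Oc1ccc([C@@H]2OCO[C@@H]2/C=C/COC(C)=O)cc1OC
A1 | alternative 1 | 4-(benzyloxy)-3-methoxybenzaldehyde | COc1cc(C=O)ccc1OCc1ccccc1
A2 | alternative 1 | (trimethylsilyl)methanol | C[Si](C)(C)CO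
A3 | alternative 1 | (R)-5-[4-(benzyloxy)-3-methoxyphenyl]furan-2(5H)-one | COc1cc([C@H]2C=CC(=O)O2)ccc1OCc1ccccc1
A4 | alternative 1 | cis-fused 4,8-bis[4-(benzyloxy)-3-methoxyphenyl]-3,7-dioxabicyclo[3.3.0]octan-2-one, both aryl groups exo | COc1cc([C@H]2[C@@H]3CO[C@@H](c4ccc(OCc5ccccc5)c(OC)c4)[C@@H]3C(=O)O2)ccc1OCc1ccccc1
A5 | alternative 2 | (3S)-3-[4-(benzyloxy)-3-methoxyphenyl]-2-iodo-3-(prop-2-en-1-yloxy)propyl 4-(benzyloxy)benzoate, mixture of C2 epimers | COc1cc([C@H](OCC=C)C(I)COC(=O)c2ccc(OCc3ccccc3)cc2)ccc1OCc1ccccc1
A6 | alternative 2 | 1-(benzyloxy)-4-iodo-2-methoxybenzene | COc1cc(I)ccc1OCc1ccccc1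
A7 | alternative 2 | tri-O-benzylagastinol | COc1cc(C[C@@H]2CO[C@@H](c3ccc(OCc4ccccc4)c(OC)c3)[C@@H]2COC(=O)c2ccc(OCc3ccccc3)cc2)ccc1OCc1ccccc1
A8 | alternative 3 | (2S,5R)-2-[4-(benzyloxy)-3-methoxyphenyl]-5-{[4-(benzyloxy)-3-methoxyphenyl]methyl}-3-diazooxan-4-one | COc1cc(C[C@@H]2CO[C@@H](c3ccc(OCc4ccccc4)c(OC)c3)C(=[N+]=[N-])C2=O)ccc1OCc1ccccc1
A9 | alternative 3 | methyl (2R,3R,4S)-2-[4-(benzyloxy)-3-methoxyphenyl]-4-{[4-(benzyloxy)-3-methoxyphenyl]methyl}oxolane-3-carboxylate | COc1cc(C[C@@H]2CO[C@@H](c3ccc(OCc4ccccc4)c(OC)c3)[C@@H]2C(=O)OC)ccc1OCc1ccccc1
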